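## Retrosynthetic overview

1. Target 33 comes from tetra-MOM flavanone 32 by acetal cleavage; the (2S) centre is secured one step earlier by a Ru-catalysed transfer-hydrogenative kinetic resolution of the C2-epimer pair 31.
2. Ring C is the last ring formed, by oxa-Michael closure of 2'-hydroxychalcone 30. Chalcone 30 comes from the key intermolecular Claisen–Schmidt aldol condensation of ring A methyl ketone 23 with ring B aldehyde 28.
3. Ketone 23 is built on phloroglucinol by three successive directed ortho-metalations (prenyl, C3 acid chain, acetyl). One oxygen carries TIPS, then THP, so that only the future O1 is free at the cyclisation.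
4. The (R)-lavandulyl centre comes from an Evans alkylation of the ring-bound N-propanoyl oxazolidinone with prenyl bromide, followed by CO2H → COCH3 → C(CH3)=CH2.
5. Aldehyde 28 comes from 5-methoxyresorcinol (bis-MOM ether, lithiation, formylation). Rings A and B are bought as arenes.

Assumption: the acetal carbon of the THP group is left undefined (both epimers are carried through steps 5–12; the group is removed in step 13). The target is read as (2S) at the chromanone carbon and (R) in the lavandulyl chain.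

Abbreviations: MOM = CH2OCH3; THP = oxan-2-yl; prenyl = 3-methylbut-2-en-1-yl; lavandulyl = (2R)-5-methyl-2-(prop-1-en-2-yl)hex-4-en-1-yl.

## Route

Step 1
Reactants: 1 phloroglucinol
Product: 2 3,5-bis(methoxymethoxy)phenol
Conditions: MOMCl (2.0 equiv), i-Pr2NEt (2.2 equiv), DMF, 0 °C → rt; chromatography, mono- and tris-ethers recycled
Reagents that add atoms: chloromethyl methyl ether (MOMCl) COCCl
Why: Williamson-type O-alkylation of three equivalent phenols, stopped statistically at the bis-ether, leaves the single OH that becomes ring oxygen O1.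

Step 2
Reactants: 2 3,5-bis(methoxymethoxy)phenol
Product: 3 [3,5-bis(methoxymethoxy)phenoxy]tri(propan-2-yl)silane
Conditions: TIPSCl, imidazole, DMF, rt
Reagents that add atoms: chlorotri(propan-2-yl)silane (TIPSCl) CC(C)[Si](Cl)(C(C)C)C(C)C
Why: Phenol silylation gives a bulky, non-coordinating ether that survives n-BuLi and does not direct metalation to its own ortho positions.

Step 3
Reactants: 3 [3,5-bis(methoxymethoxy)phenoxy]tri(propan-2-yl)silane
Product: 5 [3,5-bis(methoxymethoxy)-4-prenylphenoxy]tri(propan-2-yl)silane, via aryllithium 4 (not isolated)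
Conditions: n-BuLi, THF, 0 °C, 1 h; CuBr·SMe2 (10 mol %), prenyl bromide, −40 °C → rt
Reagents that add atoms: prenyl bromide CC(C)=CCBr
Why: Directed ortho-metalation occurs at the only C–H flanked by two chelating OMOM groups, and copper-catalysed SN2 allylation of the aryllithium gives the linear prenyl arene.

Step 4
Reactants: 5 [3,5-bis(methoxymethoxy)-4-prenylphenoxy]tri(propan-2-yl)silane
Product: 6 3,5-bis(methoxymethoxy)-4-prenylphenol
Conditions: Bu4NF, AcOH, THF, 0 °C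
Reagents that add atoms: none
Why: Fluoride-mediated desilylation frees the one phenol that is para to the prenyl group; MOM ethers and the alkene are inert.

Step 5
Reactants: 6 3,5-bis(methoxymethoxy)-4-prenylphenol
Product: 7 2-[3,5-bis(methoxymethoxy)-4-prenylphenoxy]oxane
Conditions: 3,4-dihydro-2H-pyran, PPTS (5 mol %), CH2Cl2, rt
Reagents that add atoms: 3,4-dihydro-2H-pyran C1=COCCC1
Why: Acid-catalysed acetalisation gives a THP ether that directs ortho-metalation and can later be removed while the MOM ethers stay.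

Step 6
Reactants: 7 2-[3,5-bis(methoxymethoxy)-4-prenylphenoxy]oxane
Product: 10 3-[2,4-bis(methoxymethoxy)-3-prenyl-6-(oxan-2-yloxy)phenyl]propanoic acid, via aryllithium 8 (not isolated), via arylmagnesium bromide 9 (not isolated)
Conditions: n-BuLi, TMEDA, THF, −20 → 0 °C; MgBr2·OEt2, −20 °C; CuBr·SMe2 (10 mol %), β-propiolactone, −30 → 0 °C; aq. NH4Cl then citric acid to pH 5, 0 °C
Reagents that add atoms: β-propiolactone (oxetan-2-one) O=C1CCO1
Why: Directed ortho-metalation between OTHP and OMOM (two equivalent sites), Li-to-Mg transmetalation and copper-catalysed SN2 alkyl–oxygen opening of the β-lactone deliver the 3-arylpropanoic acid in one pot.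

Step 7
Reactants: 10 3-[2,4-bis(methoxymethoxy)-3-prenyl-6-(oxan-2-yloxy)phenyl]propanoic acid
Product: 12 (4R)-4-benzyl-3-{3-[2,4-bis(methoxymethoxy)-3-prenyl-6-(oxan-2-yloxy)phenyl]propanoyl}-1,3-oxazolidin-2-one, via mixed pivalic anhydride 11 (not isolated)
Conditions: PivCl, Et3N, THF, −20 °C; LiCl, (R)-4-benzyl-1,3-oxazolidin-2-one, −20 °C → rt
Reagents that add atoms: (R)-4-benzyl-1,3-oxazolidin-2-one O=C1N[C@H](Cc2ccccc2)CO1
Why: Mixed-anhydride N-acylation attaches the Evans auxiliary under mild, non-acidic conditions that leave the THP and MOM acetals intact.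

Step 8
Reactants: 12 (4R)-4-benzyl-3-{3-[2,4-bis(methoxymethoxy)-3-prenyl-6-(oxan-2-yloxy)phenyl]propanoyl}-1,3-oxazolidin-2-one
Product: 14 (4R)-4-benzyl-3-[(2R)-2-{[2,4-bis(methoxymethoxy)-3-prenyl-6-(oxan-2-yloxy)phenyl]methyl}-5-methylhex-4-enoyl]-1,3-oxazolidin-2-one, via sodium Z-enolate 13 (not isolated)
Conditions: NaN(SiMe3)2, THF, −78 °C; prenyl bromide, −78 → −40 °C
Reagents that add atoms: prenyl bromide CC(C)=CCBr
Why: Evans asymmetric alkylation, in which the chelated Z-enolate is attacked by prenyl bromide on the face opposite the (4R)-benzyl group, sets the (2R) centre (dr ≥ 95:5) that becomes the lavandulyl stereocentre.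

Step 9
Reactants: 14 (4R)-4-benzyl-3-[(2R)-2-{[2,4-bis(methoxymethoxy)-3-prenyl-6-(oxan-2-yloxy)phenyl]methyl}-5-methylhex-4-enoyl]-1,3-oxazolidin-2-one
Product: 16 (2R)-2-{[2,4-bis(methoxymethoxy)-3-prenyl-6-(oxan-2-yloxy)phenyl]methyl}-5-methylhex-4-enoic acid, via lithium peroxycarboxylate 15 (not isolated)
Conditions: LiOH, H2O2, THF/H2O 3:1, 0 °C; Na2SO3; 0.5 M HCl to pH 4, 0 °C
Reagents that add atoms: hydrogen peroxide (as LiOOH) OO
Why: Hydroperoxide-mediated exocyclic imide cleavage releases the acid without epimerisation and returns the auxiliary.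

Step 10
Reactants: 16 (2R)-2-{[2,4-bis(methoxymethoxy)-3-prenyl-6-(oxan-2-yloxy)phenyl]methyl}-5-methylhex-4-enoic acid
Product: 18 (3R)-3-{[2,4-bis(methoxymethoxy)-3-prenyl-6-(oxan-2-yloxy)phenyl]methyl}-6-methylhept-5-en-2-one, via dilithium gem-diolate 17 (not isolated)
Conditions: MeLi (3.0 equiv), Et2O/THF, −20 → 0 °C; inverse quench into cold pH 7 buffer
Reagents that add atoms: methyllithium [Li]C
Why: Organolithium addition to the lithium carboxylate stops at a stable gem-diolate that gives the methyl ketone only on quench, so neither over-addition nor α-epimerisation occurs.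

Step 11
Reactants: 18 (3R)-3-{[2,4-bis(methoxymethoxy)-3-prenyl-6-(oxan-2-yloxy)phenyl]methyl}-6-methylhept-5-en-2-one
Product: 19 2-[2-lavandulyl-3,5-bis(methoxymethoxy)-4-prenylphenoxy]oxane
Conditions: Cp2TiMe2 (2.5 equiv), toluene/THF, 65 °C, dark
Reagents that add atoms: dimethyltitanocene Cp2TiMe2 C[Ti+2]C.c1cc[cH-]c1.c1cc[cH-]c1
Why: Petasis methylenation is non-basic, so the ketone becomes the isopropenyl group without touching the adjacent stereocentre, which completes the (R)-lavandulyl chain.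

Step 12
Reactants: 19 2-[2-lavandulyl-3,5-bis(methoxymethoxy)-4-prenylphenoxy]oxane
Product: 22 1-[5-lavandulyl-2,4-bis(methoxymethoxy)-6-(oxan-2-yloxy)-3-prenylphenyl]ethan-1-one, via aryllithium 20 (not isolated), via lithium hemiaminal adduct 21 (not isolated)
Conditions: n-BuLi, TMEDA, THF, −20 → 0 °C; N-methoxy-N-methylacetamide, −78 °C → rt; aq. NH4Cl
Reagents that add atoms: N-methoxy-N-methylacetamide CC(=O)N(C)OC
Why: Directed ortho-metalation at the last ring C–H (flanked by OTHP and OMOM) followed by Weinreb-amide acylation stops cleanly at the aryl methyl ketone.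

Step 13
Reactants: 22 1-[5-lavandulyl-2,4-bis(methoxymethoxy)-6-(oxan-2-yloxy)-3-prenylphenyl]ethan-1-one
Product: 23 1-[2-hydroxy-3-lavandulyl-4,6-bis(methoxymethoxy)-5-prenylphenyl]ethan-1-one
Conditions: PPTS (20 mol %), MeOH, 40 °C
Reagents that add atoms: none
Why: Mild transacetalisation removes the THP acetal far faster than the aryl MOM ethers, so only the phenol between the acetyl and lavandulyl groups is freed.

Step 14
Reactants: 24 5-methoxyresorcinol
Product: 25 1-methoxy-3,5-bis(methoxymethoxy)benzene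
Conditions: MOMCl (2.5 equiv), i-Pr2NEt, CH2Cl2, 0 °C → rt
Reagents that add atoms: chloromethyl methyl ether (MOMCl) COCCl
Why: Exhaustive Williamson-type O-alkylation protects both phenols as base-stable acetals that also direct the next metalation.

Step 15
Reactants: 25 1-methoxy-3,5-bis(methoxymethoxy)benzene
Product: 28 4-methoxy-2,6-bis(methoxymethoxy)benzaldehyde, via aryllithium 26 (not isolated), via lithium hemiaminal alkoxide 27 (not isolated)
Conditions: n-BuLi, TMEDA, THF, 0 °C; DMF, −78 °C → rt; aq. NH4Cl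
Reagents that add atoms: N,N-dimethylformamide CN(C)C=O
Why: Directed ortho-metalation favours the C–H between the two OMOM groups (stronger directors than OMe), and DMF formylation gives the ring B aldehyde.

Step 16
Reactants: 23 1-[2-hydroxy-3-lavandulyl-4,6-bis(methoxymethoxy)-5-prenylphenyl]ethan-1-one; 28 4-methoxy-2,6-bis(methoxymethoxy)benzaldehyde
Product: 30 (E)-1-[2-hydroxy-3-lavandulyl-4,6-bis(methoxymethoxy)-5-prenylphenyl]-3-[4-methoxy-2,6-bis(methoxymethoxy)phenyl]prop-2-en-1-one, via aldol adduct 29 (not isolated)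
Conditions: KOH (10 equiv), EtOH/H2O, rt → 40 °C, 48 h, argon; AcOH to pH 6, 0 °C
Reagents that add atoms: none
Why: Claisen–Schmidt crossed aldol condensation between the only enolisable partner (the methyl ketone) and the non-enolisable aldehyde, followed by E1cB dehydration, gives the (E)-chalcone and joins rings A and B.

Step 17
Reactants: 30 (E)-1-[2-hydroxy-3-lavandulyl-4,6-bis(methoxymethoxy)-5-prenylphenyl]-3-[4-methoxy-2,6-bis(methoxymethoxy)phenyl]prop-2-en-1-one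
Product: 31 8-lavandulyl-2-[4-methoxy-2,6-bis(methoxymethoxy)phenyl]-5,7-bis(methoxymethoxy)-6-prenylchroman-4-one as a 1:1 mixture of C2 epimers
Conditions: NaOAc (10 equiv), EtOH/H2O, reflux, 24–36 h; unreacted 30 recycled
Reagents that add atoms: none
Why: Base-mediated 6-endo intramolecular oxa-Michael addition closes ring C through the only free phenol, which fixes the 8-lavandulyl-6-prenyl regiochemistry while C2 forms without control.

Step 18
Reactants: 31 8-lavandulyl-2-[4-methoxy-2,6-bis(methoxymethoxy)phenyl]-5,7-bis(methoxymethoxy)-6-prenylchroman-4-one as a 1:1 mixture of C2 epimers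
Product: 32 (2S)-8-lavandulyl-2-[4-methoxy-2,6-bis(methoxymethoxy)phenyl]-5,7-bis(methoxymethoxy)-6-prenylchroman-4-one
Conditions: RuCl(p-cymene)[(R,R)-TsDPEN] (3 mol %), HCO2H/Et3N 5:2, EtOAc, 30 °C, stopped at 52–55 % conversion; SiO2 chromatography
Reagents that add atoms: none
Why: Noyori asymmetric transfer hydrogenation used as a kinetic resolution: the (R,R) catalyst reduces the (2R) epimer fast to the cis-(2R,4R) alcohol and leaves the (2S) ketone, so the C2 centre is set by catalyst control while the remote lavandulyl centre is a spectator.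

Step 19
Reactants: 32 (2S)-8-lavandulyl-2-[4-methoxy-2,6-bis(methoxymethoxy)phenyl]-5,7-bis(methoxymethoxy)-6-prenylchroman-4-one
Product: 33 (2S)-2-(2,6-dihydroxy-4-methoxyphenyl)-5,7-dihydroxy-8-lavandulyl-6-prenylchroman-4-one (CNP0301909.2)
Conditions: 3 M aq. HCl/MeOH 1:5, 45 °C, 2–3 h; NaHCO3 to pH 6 at 0 °C; rapid chromatography, no base contact
Reagents that add atoms: none
Why: Acid-catalysed acetal methanolysis removes all four MOM ethers at a temperature low enough to spare the prenyl and isopropenyl alkenes, and avoiding base prevents chalcone ring-opening that would scramble C2.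

## Compound list

1 | phloroglucinol (benzene-1,3,5-triol) | Oc1cc(O)cc(O)c1 | starting material
2 | 3,5-bis(methoxymethoxy)phenol | COCOc1cc(O)cc(OCOC)c1 | intermediate
3 | [3,5-bis(methoxymethoxy)phenoxy]tri(propan-2-yl)silane | COCOc1cc(O[Si](C(C)C)(C(C)C)C(C)C)cc(OCOC)c1 | intermediate
4 | {2,6-bis(methoxymethoxy)-4-[tri(propan-2-yl)silyloxy]phenyl}lithium (formed in situ) | [Li]c1c(OCOC)cc(O[Si](C(C)C)(C(C)C)C(C)C)cc1OCOC | intermediate
5 | [3,5-bis(methoxymethoxy)-4-(3-methylbut-2-en-1-yl)phenoxy]tri(propan-2-yl)silane | CC(C)=CCc1c(OCOC)cc(O[Si](C(C)C)(C(C)C)C(C)C)cc1OCOC | intermediate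
6 | 3,5-bis(methoxymethoxy)-4-(3-methylbut-2-en-1-yl)phenol | CC(C)=CCc1c(OCOC)cc(O)cc1OCOC | intermediate
7 | 2-[3,5-bis(methoxymethoxy)-4-(3-methylbut-2-en-1-yl)phenoxy]oxane | CC(C)=CCc1c(OCOC)cc(OC2CCCCO2)cc1OCOC | intermediate
8 | [2,4-bis(methoxymethoxy)-3-(3-methylbut-2-en-1-yl)-6-(oxan-2-yloxy)phenyl]lithium (formed in situ) | [Li]c1c(OCOC)c(CC=C(C)C)c(OCOC)cc1OC1CCCCO1 | intermediate
9 | [2,4-bis(methoxymethoxy)-3-(3-methylbut-2-en-1-yl)-6-(oxan-2-yloxy)phenyl]magnesium bromide (formed in situ) | Br[Mg]c1c(OCOC)c(CC=C(C)C)c(OCOC)cc1OC1CCCCO1 | intermediate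
10 | 3-[2,4-bis(methoxymethoxy)-3-(3-methylbut-2-en-1-yl)-6-(oxan-2-yloxy)phenyl]propanoic acid | OC(=O)CCc1c(OCOC)c(CC=C(C)C)c(OCOC)cc1OC1CCCCO1 | intermediate
11 | mixed anhydride of 10 with pivalic acid (formed in situ) | CC(C)(C)C(=O)OC(=O)CCc1c(OCOC)c(CC=C(C)C)c(OCOC)cc1OC1CCCCO1 | intermediate
12 | (4R)-4-benzyl-3-{3-[2,4-bis(methoxymethoxy)-3-(3-methylbut-2-en-1-yl)-6-(oxan-2-yloxy)phenyl]propanoyl}-1,3-oxazolidin-2-one | O=C(CCc1c(OCOC)c(CC=C(C)C)c(OCOC)cc1OC1CCCCO1)N1C(=O)OC[C@H]1Cc1ccccc1 | intermediate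
13 | sodium (Z)-enolate of 12 (formed in situ) | [Na]O/C(=C\Cc1c(OCOC)c(CC=C(C)C)c(OCOC)cc1OC1CCCCO1)N1C(=O)OC[C@H]1Cc1ccccc1 | intermediate
14 | (4R)-4-benzyl-3-[(2R)-2-{[2,4-bis(methoxymethoxy)-3-(3-methylbut-2-en-1-yl)-6-(oxan-2-yloxy)phenyl]methyl}-5-methylhex-4-enoyl]-1,3-oxazolidin-2-one | CC(C)=CC[C@H](Cc1c(OCOC)c(CC=C(C)C)c(OCOC)cc1OC1CCCCO1)C(=O)N1C(=O)OC[C@H]1Cc1ccccc1 | intermediate
15 | lithium (2R)-2-{[2,4-bis(methoxymethoxy)-3-(3-methylbut-2-en-1-yl)-6-(oxan-2-yloxy)phenyl]methyl}-5-methylhex-4-eneperoxoate (formed in situ) | CC(C)=CC[C@H](Cc1c(OCOC)c(CC=C(C)C)c(OCOC)cc1OC1CCCCO1)C(=O)OO[Li] | intermediate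
16 | (2R)-2-{[2,4-bis(methoxymethoxy)-3-(3-methylbut-2-en-1-yl)-6-(oxan-2-yloxy)phenyl]methyl}-5-methylhex-4-enoic acid | CC(C)=CC[C@H](Cc1c(OCOC)c(CC=C(C)C)c(OCOC)cc1OC1CCCCO1)C(=O)O | intermediate
17 | dilithium gem-diolate from 16 and MeLi (formed in situ) | CC(C)=CC[C@H](Cc1c(OCOC)c(CC=C(C)C)c(OCOC)cc1OC1CCCCO1)C(C)(O[Li])O[Li] | intermediate
18 | (3R)-3-{[2,4-bis(methoxymethoxy)-3-(3-methylbut-2-en-1-yl)-6-(oxan-2-yloxy)phenyl]methyl}-6-methylhept-5-en-2-one | CC(C)=CC[C@H](Cc1c(OCOC)c(CC=C(C)C)c(OCOC)cc1OC1CCCCO1)C(C)=O | intermediate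
19 | 2-{3,5-bis(methoxymethoxy)-2-[(2R)-5-methyl-2-(prop-1-en-2-yl)hex-4-en-1-yl]-4-(3-methylbut-2-en-1-yl)phenoxy}oxane | CC(C)=CC[C@H](Cc1c(OCOC)c(CC=C(C)C)c(OCOC)cc1OC1CCCCO1)C(C)=C | intermediate
20 | aryllithium from 19, lithiated between OTHP and OMOM (formed in situ) | CC(C)=CC[C@H](Cc1c(OCOC)c(CC=C(C)C)c(OCOC)c([Li])c1OC1CCCCO1)C(C)=C | intermediate
21 | lithium hemiaminal adduct of 20 with N-methoxy-N-methylacetamide (formed in situ) | CC(C)=CC[C@H](Cc1c(OCOC)c(CC=C(C)C)c(OCOC)c(C(C)(O[Li])N(C)OC)c1OC1CCCCO1)C(C)=C | intermediate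
22 | 1-{2,4-bis(methoxymethoxy)-5-[(2R)-5-methyl-2-(prop-1-en-2-yl)hex-4-en-1-yl]-3-(3-methylbut-2-en-1-yl)-6-(oxan-2-yloxy)phenyl}ethan-1-one | CC(C)=CC[C@H](Cc1c(OCOC)c(CC=C(C)C)c(OCOC)c(C(C)=O)c1OC1CCCCO1)C(C)=C | intermediate
23 | 1-{2-hydroxy-4,6-bis(methoxymethoxy)-3-[(2R)-5-methyl-2-(prop-1-en-2-yl)hex-4-en-1-yl]-5-(3-methylbut-2-en-1-yl)phenyl}ethan-1-one | CC(C)=CC[C@H](Cc1c(OCOC)c(CC=C(C)C)c(OCOC)c(C(C)=O)c1O)C(C)=C | intermediate
24 | 5-methoxyresorcinol (5-methoxybenzene-1,3-diol) | COc1cc(O)cc(O)c1 | starting material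
25 | 1-methoxy-3,5-bis(methoxymethoxy)benzene | COCOc1cc(OC)cc(OCOC)c1 | intermediate
26 | [4-methoxy-2,6-bis(methoxymethoxy)phenyl]lithium (formed in situ) | [Li]c1c(OCOC)cc(OC)cc1OCOC | intermediate
27 | lithium (dimethylamino)[4-methoxy-2,6-bis(methoxymethoxy)phenyl]methanolate (formed in situ) | CN(C)C(O[Li])c1c(OCOC)cc(OC)cc1OCOC | intermediate
28 | 4-methoxy-2,6-bis(methoxymethoxy)benzaldehyde | O=Cc1c(OCOC)cc(OC)cc1OCOC | intermediate
29 | 3-hydroxy-1-{2-hydroxy-4,6-bis(methoxymethoxy)-3-[(2R)-5-methyl-2-(prop-1-en-2-yl)hex-4-en-1-yl]-5-(3-methylbut-2-en-1-yl)phenyl}-3-[4-methoxy-2,6-bis(methoxymethoxy)phenyl]propan-1-one (formed in situ) | CC(C)=CC[C@H](Cc1c(OCOC)c(CC=C(C)C)c(OCOC)c(C(=O)CC(O)c2c(OCOC)cc(OC)cc2OCOC)c1O)C(C)=C | intermediate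
30 | (E)-1-{2-hydroxy-4,6-bis(methoxymethoxy)-3-[(2R)-5-methyl-2-(prop-1-en-2-yl)hex-4-en-1-yl]-5-(3-methylbut-2-en-1-yl)phenyl}-3-[4-methoxy-2,6-bis(methoxymethoxy)phenyl]prop-2-en-1-one | CC(C)=CC[C@H](Cc1c(OCOC)c(CC=C(C)C)c(OCOC)c(C(=O)/C=C/c2c(OCOC)cc(OC)cc2OCOC)c1O)C(C)=C | intermediate
31 | 2-[4-methoxy-2,6-bis(methoxymethoxy)phenyl]-5,7-bis(methoxymethoxy)-8-[(2R)-5-methyl-2-(prop-1-en-2-yl)hex-4-en-1-yl]-6-(3-methylbut-2-en-1-yl)-2,3-dihydro-4H-chromen-4-one, 1:1 C2 epimers | C=C(C)[C@H](CC=C(C)C)Cc1c(OCOC)c(CC=C(C)C)c(OCOC)c2c1OC(c1c(OCOC)cc(OC)cc1OCOC)CC2=O | intermediate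
32 | (2S)-2-[4-methoxy-2,6-bis(methoxymethoxy)phenyl]-5,7-bis(methoxymethoxy)-8-[(2R)-5-methyl-2-(prop-1-en-2-yl)hex-4-en-1-yl]-6-(3-methylbut-2-en-1-yl)-2,3-dihydro-4H-chromen-4-one | C=C(C)[C@H](CC=C(C)C)Cc1c(OCOC)c(CC=C(C)C)c(OCOC)c2c1O[C@H](c1c(OCOC)cc(OC)cc1OCOC)CC2=O | intermediate
33 | (2S)-2-(2,6-dihydroxy-4-methoxyphenyl)-5,7-dihydroxy-8-[(2R)-5-methyl-2-(prop-1-en-2-yl)hex-4-en-1-yl]-6-(3-methylbut-2-en-1-yl)-2,3-dihydro-4H-chromen-4-one | C=C(C)[C@H](CC=C(C)C)Cc1c(O)c(CC=C(C)C)c(O)c2c1O[C@H](c1c(O)cc(OC)cc1O)CC2=O | target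

## Summary and risks

Total step count: 19. Longest linear sequence: 17 steps (1–13, then 16–19); the ring B aldehyde takes 2 steps (14–15).

Three steps most likely to fail:

1. Step 6. The ring lithiation has to beat deprotonation of the benzylic/allylic CH2 of the prenyl group, and the lactone opening uses a di-ortho-substituted aryl nucleophile. The fallback sets out from 6 and comes back at 10 without any metalation of a prenylated ring. O-Allylation of 6 (allyl bromide, K2CO3, acetone) gives 5-(allyloxy)-1,3-bis(methoxymethoxy)-2-(3-methylbut-2-en-1-yl)benzene F1. An aromatic Claisen rearrangement (PhNEt2, 190 °C; both ortho positions equivalent, para position blocked) gives 2-allyl-3,5-bis(methoxymethoxy)-4-(3-methylbut-2-en-1-yl)phenol F2. Dihydropyran/PPTS gives 2-[2-allyl-3,5-bis(methoxymethoxy)-4-(3-methylbut-2-en-1-yl)phenoxy]oxane F3. 9-BBN in THF hydroborates only the terminal alkene to give 9-{3-[2,4-bis(methoxymethoxy)-3-(3-methylbut-2-en-1-yl)-6-(oxan-2-yloxy)phenyl]propyl}-9-borabicyclo[3.3.1]nonane F4, which NaOH/H2O2 oxidises to 3-[2,4-bis(methoxymethoxy)-3-(3-methylbut-2-en-1-yl)-6-(oxan-2-yloxy)phenyl]propan-1-ol F5. TEMPO/PhI(OAc)2 in MeCN/pH 7 buffer then oxidises F5 through 3-[2,4-bis(methoxymethoxy)-3-(3-methylbut-2-en-1-yl)-6-(oxan-2-yloxy)phenyl]propanal F6 to acid 10.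

2. Step 12. This is a third ring metalation on a fully loaded ring that carries two side chains with acidic allylic/benzylic hydrogens, followed by acylation of a very hindered aryllithium. The fallback sets out from 19 and comes back at 23 without strong base. PPTS/MeOH removes the THP group to give 3,5-bis(methoxymethoxy)-2-[(2R)-5-methyl-2-(prop-1-en-2-yl)hex-4-en-1-yl]-4-(3-methylbut-2-en-1-yl)phenol F7. Magnesium-mediated ortho-formylation (MgCl2, Et3N, paraformaldehyde, MeCN, reflux; only one free ortho position) gives 2-hydroxy-4,6-bis(methoxymethoxy)-3-[(2R)-5-methyl-2-(prop-1-en-2-yl)hex-4-en-1-yl]-5-(3-methylbut-2-en-1-yl)benzaldehyde F8. MeMgBr (3 equiv, THF, −78 → 0 °C) gives 1-{2-hydroxy-4,6-bis(methoxymethoxy)-3-[(2R)-5-methyl-2-(prop-1-en-2-yl)hex-4-en-1-yl]-5-(3-methylbut-2-en-1-yl)phenyl}ethan-1-ol F9 (carbinol epimers). Immediate oxidation with activated MnO2 in CH2Cl2 gives ketone 23.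

3. Step 18. The carbonyl is flanked by the 5-OMOM group, so the transfer hydrogenation may be slow or poorly selective between the C2 epimers. The fallback sets out from 31 and comes back at 33 by physical separation instead of catalysis. The four MOM ethers are cleaved first (HCl/MeOH as in step 19) to give 2-(2,6-dihydroxy-4-methoxyphenyl)-5,7-dihydroxy-8-[(2R)-5-methyl-2-(prop-1-en-2-yl)hex-4-en-1-yl]-6-(3-methylbut-2-en-1-yl)-2,3-dihydro-4H-chromen-4-one as the C2-epimer pair F10. The two diastereomers are then separated by preparative HPLC on an amylose tris(3,5-dimethylphenylcarbamate) phase (hexane/i-PrOH, 0.1 % formic acid); the (2S) isomer is 33.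

Further compounds

F1 | step 6 | 5-(allyloxy)-1,3-bis(methoxymethoxy)-2-(3-methylbut-2-en-1-yl)benzene | C=CCOc1cc(OCOC)c(CC=C(C)C)c(OCOC)c1
F2 | step 6 | 2-allyl-3,5-bis(methoxymethoxy)-4-(3-methylbut-2-en-1-yl)phenol | C=CCc1c(O)cc(OCOC)c(CC=C(C)C)c1OCOC
F3 | step 6 | 2-[2-allyl-3,5-bis(methoxymethoxy)-4-(3-methylbut-2-en-1-yl)phenoxy]oxane | C=CCc1c(OC2CCCCO2)cc(OCOC)c(CC=C(C)C)c1OCOC
F4 | step 6 | 9-{3-[2,4-bis(methoxymethoxy)-3-(3-methylbut-2-en-1-yl)-6-(oxan-2-yloxy)phenyl]propyl}-9-borabicyclo[3.3.1]nonane | C1CCC2CCCC1B2CCCc1c(OC2CCCCO2)cc(OCOC)c(CC=C(C)C)c1OCOC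
F5 | step 6 | 3-[2,4-bis(methoxymethoxy)-3-(3-methylbut-2-en-1-yl)-6-(oxan-2-yloxy)phenyl]propan-1-ol | OCCCc1c(OC2CCCCO2)cc(OCOC)c(CC=C(C)C)c1OCOC
F6 | step 6 | 3-[2,4-bis(methoxymethoxy)-3-(3-methylbut-2-en-1-yl)-6-(oxan-2-yloxy)phenyl]propanal | O=CCCc1c(OC2CCCCO2)cc(OCOC)c(CC=C(C)C)c1OCOC
F7 | step 12 | 3,5-bis(methoxymethoxy)-2-[(2R)-5-methyl-2-(prop-1-en-2-yl)hex-4-en-1-yl]-4-(3-methylbut-2-en-1-yl)phenol | CC(C)=CC[C@H](Cc1c(OCOC)c(CC=C(C)C)c(OCOC)cc1O)C(C)=C
F8 | step 12 | 2-hydroxy-4,6-bis(methoxymethoxy)-3-[(2R)-5-methyl-2-(prop-1-en-2-yl)hex-4-en-1-yl]-5-(3-methylbut-2-en-1-yl)benzaldehyde | CC(C)=CC[C@H](Cc1c(OCOC)c(CC=C(C)C)c(OCOC)c(C=O)c1O)C(C)=C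
F9 | step 12 | 1-{2-hydroxy-4,6-bis(methoxymethoxy)-3-[(2R)-5-methyl-2-(prop-1-en-2-yl)hex-4-en-1-yl]-5-(3-methylbut-2-en-1-yl)phenyl}ethan-1-ol | CC(C)=CC[C@H](Cc1c(OCOC)c(CC=C(C)C)c(OCOC)c(C(C)O)c1O)C(C)=C
F10 | step 18 | 2-(2,6-dihydroxy-4-methoxyphenyl)-5,7-dihydroxy-8-[(2R)-5-methyl-2-(prop-1-en-2-yl)hex-4-en-1-yl]-6-(3-methylbut-2-en-1-yl)-2,3-dihydro-4H-chromen-4-one, C2-epimer pair | C=C(C)[C@H](CC=C(C)C)Cc1c(O)c(CC=C(C)C)c(O)c2c1OC(c1c(O)cc(OC)cc1O)CC2=O
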